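The closed, stirred vessel holds first end groups and second end groups that join into links, with third end groups alongside, and you want to know what stands at the look and which remedy pays.

the same everywhere: first end groups 0.20 M; temperature 5 °C
- zeta: second end groups 0.196 M; third end groups 0.050 M; the very flask that is asked about, followed so far
- eta: second end groups 0.098 M; third end groups 0.050 M; run made earlier
- flask: second end groups 0.196 M; third end groups 0.0500 M; time 15 h

- zeta (time / h: links / %, first end groups / %): 1.50: 24.2, 75.0; 3.00: 37.2, 63.4; 5.00: 46.1, 53.9; 6.00: 50.1, 50.3; 8.00: 53.8, 45.6; 10.0: 55.8, 42.3
- eta (time / h: links / %, first end groups / %): 1.00: 9.7, 89.7; 2.00: 16.1, 82.9; 3.00: 22.1, 77.8; 4.00: 24.7, 75.0; 5.00: 27.4, 71.7; 6.00: 29.9, 69.1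

(scatter of a reading: 0.5 percentage points)

- links taken out counts as made
- the numbers in the tables scatter with a standard deviation of 0.5 percentage points
- the earlier runs do not show what temperature does; that part of a forecast is a guess
- additions bring no volume worth counting

- north-west: at 15 h add second end groups, 100% of the amount charged, then wait 15 h
- north-east: change nothing and wait 15 h more
- south: at 15 h raise the temperature by 15 K, then wait 15 h
- west: at 15 h take out 90% of the links then present, then wait 15 h

1. links, in percent of the first end groups first charged, at 15 h
2. the remedy with the largest gain of links, or "none" below 2 percentage points (north-west / north-east / south / west / none)
3. links present, with what was taken out counted in, in percent of the first end groups first charged, after north-west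
4. links present, with what was taken out counted in, in percent of the first end groups first charged, after south

Begin with the first instants of the zeta run, which is the asked flask followed so far. The two end groups are charged nearly equally, so the simple second-order rule applied to the first end groups read at 1.50 h gives a rate constant, as a reading with its scatter, of 1.11 /M/h. Turn that into a time: 3.18 h is the link half-life, the time in which first end groups would halve by the forward step with second end groups at their full charge, and you divide it by the fraction of second end groups left to get its value later.

At the last reading of the zeta run, at 10.0 h, links stand at 55.8%, so if second end groups went into links and nowhere else, their fraction left would be 43.1% and the half-life 7.38 h. That pace would add 7.9 percentage points between the last two readings, more than the 2 points actually gained. So something slows the links beyond this balance, and the readings, which do not show second end groups, leave open whether it is a way back or a further loss of them.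

For the end, carrying the last slope forward gives you 60.8% at 15 h. North-west brings the fraction of second end groups back above a whole charge and the half-life below 3.18 h, so that is your choice.

The forecast gave 58%, which is lower than your figure, then north-west as best, 80% after north-west and 50% after south, holding that zeta “fits a reversible link formation”.

The flask gives 61.5%, with north-west best at a gain of 26 points, 87.8% after north-west and 54.6% after south.

    first end groups + second end groups ⇌ links (K = 140 /M, k = 1.20 /M/h, Ea = 69.0 kJ/mol, ΔH = −37.0 kJ/mol)
    2 second end groups → homo dimer (k = 0.280 /M/h, Ea = 57.0 kJ/mol)
    second end groups → decomposition product (k = 2.40 × 10⁻⁴ /h, Ea = 94.0 kJ/mol)
    second end groups + third end groups → links of the second sort (k = 0.130 /M/h, Ea = 55.0 kJ/mol)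
    (constants at 5 °C)

At 15.0 h the flask holds 11.5% of its second end groups and 0.0223 M of homo dimer, with two second end groups in each, and your link half-life, as read from the zeta run, divided by that fraction reckons to 27.7 h, longer than the 3.18 h at the charge. The neighbouring flask has 0.050 M of first end groups and the same second end groups, which makes 3.92 equiv. A pseudo-first-order reckoning with 3.18 h leaves 3.80% of its first end groups after 15 h. But its second end groups end at 29%, where the half-life reads 11.0 h, and its first end groups end at 21.9%, with links at 78.1%.

The runs were computed on assumed constants.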